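**Plan**

1. Retrosynthesis (labdane-type numbering: ring A = C1–C5 and C10, ring B = C5–C10, side chain C11–C15): cut C9–C11 (Negishi coupling at a C8=C9 enol triflate), cut the 4-methylpent-3-enyl chain on C4 back to a formyl group, then cut ring A at C3–C4 and C5–C10 together (intramolecular Diels–Alder), which leaves an acyclic (2E,8E)-trienal.
2. Enabling feature: in ring A the bonds C3–C4 and C5–C10 lie para to each other across the C1–C2 unit, C5–C10 is the fusion bond to ring B, and C4 carries a carbon that can be a formyl group. Ring A is therefore the cyclohexene retron of a C10=C1–C2=C3 diene adding to a C4=C5 enal tethered through C6–C9.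
3. Forward: Wittig dienal, catalytic anti-crotylboration, B-alkyl Suzuki coupling and oxidation give the trienal. One cycloaddition closes rings A and B together. Then C1=C2 is saturated, the formyl group is grown into the C4 chain, and C9–OSi is taken through ketone and enol triflate to the side chain and the acid.
4. Stereochemistry: one chiral-acid-catalysed crotylboration sets C8 and C9. In the cycloaddition these relay to C4, C5 and C10 (E-enal geometry for C4, endo mode for the trans fusion, equatorial C8 methyl for the face). They are helpers and are erased when C8=C9 is formed. The (E)-enoate comes from a syn-carboalumination.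

Key step: step 7

Remark: β is the face of the C10 methyl group and α the face of H-5, so the target is the (4S,5S,10S,13E) acid with 4β-methyl, 4α-(4-methylpent-3-enyl), 5α-H and 10β-methyl; compounds 1, 2, 4, 7, 16 and 23 are assumed to be commercially available.

Step 1
Reactants: 1 prop-2-enal (acrolein); 2 2-(triphenylphosphoranylidene)propanal
Product: 3 (2E)-2-methylpenta-2,4-dienal
Conditions: 1 in excess, CH2Cl2, 0 °C to rt
Reagents that add atoms: none
Why: Wittig olefination with a formyl-stabilised ylide should react faster with unhindered acrolein than with the conjugated product and give the (E)-2-methyl-2-enal under the usual thermodynamic control of stabilised ylides.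

Step 2
Reactants: 3 (2E)-2-methylpenta-2,4-dienal; 4 2-[(2E)-but-2-en-1-yl]-4,4,5,5-tetramethyl-1,3,2-dioxaborolane
Product: 5 (3R,4R,5E)-3,5-dimethylocta-1,5,7-trien-4-ol
Conditions: (R)-3,3′-bis(2,4,6-triisopropylphenyl)-1,1′-binaphthyl-2,2′-diyl hydrogen phosphate (5 mol%), 4 Å molecular sieves, toluene, −30 °C; aq. NaHCO3
Reagents that add atoms: none
Why: Chiral-phosphoric-acid-catalysed crotylboration runs through a closed six-membered chair transition state, so the (E)-crotyl geometry gives the anti pair and the (R)-acid should direct attack to the re face of the aldehyde, setting 3R,4R as the only stereocentres made by a chiral agent in the route.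

Step 3
Reactants: 5 (3R,4R,5E)-3,5-dimethylocta-1,5,7-trien-4-ol
Product: 6 tert-butyl{[(3R,4R,5E)-3,5-dimethylocta-1,5,7-trien-4-yl]oxy}dimethylsilane
Conditions: t-BuMe2SiOTf, 2,6-lutidine, CH2Cl2, −78 to 0 °C
Reagents that add atoms: tert-butyldimethylsilyl trifluoromethanesulfonate, CC(C)(C)[Si](C)(C)OS(=O)(=O)C(F)(F)F
Why: Silylation of the hindered secondary allylic alcohol with the silyl triflate is a standard protection that masks the hydroxyl against the later allylic oxidation and the Lewis acid.

Step 4
Reactants: 7 prop-2-yn-1-ol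
Product: 9 (2E)-3-iodo-2-methylprop-2-en-1-ol, via alkenylalane 8 (not isolated)
Conditions: AlMe3 (3 equiv), Cp2ZrCl2 (0.25 equiv), CH2Cl2, 0 °C to rt; then I2, THF, −30 to 0 °C; aq. K2CO3
Reagents that add atoms: trimethylaluminium, C[Al](C)C; iodine, [I][I]
Why: Zirconium-catalysed carboalumination of the terminal alkyne is a syn addition that puts methyl on the internal carbon, and iodinolysis of the alkenyl–aluminium bond with retention gives the (E)-vinyl iodide.

Step 5
Reactants: 6 tert-butyl{[(3R,4R,5E)-3,5-dimethylocta-1,5,7-trien-4-yl]oxy}dimethylsilane; 9 (2E)-3-iodo-2-methylprop-2-en-1-ol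
Product: 11 (2E,6R,7R,8E)-7-(tert-butyldimethylsilyloxy)-2,6,8-trimethylundeca-2,8,10-trien-1-ol, via alkylborane 10 (not isolated)
Conditions: 9-borabicyclo[3.3.1]nonane (1.1 equiv), THF, 0 °C to rt; then 9, Pd(dppf)Cl2 (5 mol%), AsPh3, Cs2CO3, DMF–H2O, rt
Reagents that add atoms: none
Why: 9-BBN hydroborates the isolated monosubstituted alkene anti-Markovnikov much faster than the conjugated diene, and the primary alkylborane then undergoes B-alkyl Suzuki–Miyaura coupling with the vinyl iodide with retention of the (E) geometry.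

Step 6
Reactants: 11 (2E,6R,7R,8E)-7-(tert-butyldimethylsilyloxy)-2,6,8-trimethylundeca-2,8,10-trien-1-ol
Product: 12 (2E,6R,7R,8E)-7-(tert-butyldimethylsilyloxy)-2,6,8-trimethylundeca-2,8,10-trienal
Conditions: MnO2 (excess), CH2Cl2, rt
Reagents that add atoms: none
Why: MnO2 is a selective allylic oxidant and should convert the primary allylic alcohol into the (E)-enal without touching the silyl ether or the diene.

Step 7
Reactants: 12 (2E,6R,7R,8E)-7-(tert-butyldimethylsilyloxy)-2,6,8-trimethylundeca-2,8,10-trienal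
Product: 13 9α-(tert-butyldimethylsilyloxy)-4β,8α,10β-trimethyl-5αH-octal-1-ene-4α-carbaldehyde (trans-fused)
Conditions: Me2AlCl (1.2 equiv), CH2Cl2, −78 to −20 °C; aq. NaHCO3–Rochelle salt
Reagents that add atoms: none
Why: Complexation of Me2AlCl to the formyl oxygen lowers the LUMO of the (E)-2-methyl-2-enal, which adds across the C10=C1–C2=C3 diene in a concerted, asynchronous intramolecular Diels–Alder reaction that forms C3–C4 and C5–C10 together; the closest known reaction type is the Lewis-acid-promoted type 1 cycloaddition of (E,E)-2,8,10-undecatrienals to trans-fused octalins. Ring A closes as the new cyclohexene through the boat-like [4+2] array, and ring B closes as the four-carbon tether C6–C9 in a chair, in the fused mode with the formyl group endo and the tether anti. C4 is fixed suprafacially by the (E)-enal geometry (formyl trans to the tether, hence endo and α; methyl exo and β), and the trans C5/C10 fusion follows from the endo transition state with the C10 methyl in the inside position of the (E)-diene. The absolute sense is relayed from C8 and C9, because only one chair places the C8 methyl equatorial (axial it would meet the C10 methyl in a syn-pentane clash) with the C9 silyloxy group in the inside position next to the diene. The step needs endo over exo and one π-face over the other; the aluminium-bound aldehyde should secure the first and the anti C8/C9 pair the second, since every cis-fused or opposite-face chair carries a 1,3-diaxial or eclipsing penalty. The 1,3-diaxial C4/C10 methyl pair that develops is the main kinetic cost and is accepted because both bonds form in one ring-closing event.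

Step 8
Reactants: 13 9α-(tert-butyldimethylsilyloxy)-4β,8α,10β-trimethyl-5αH-octal-1-ene-4α-carbaldehyde
Product: 14 9α-(tert-butyldimethylsilyloxy)-4β,8α,10β-trimethyl-5αH-decalin-4α-carbaldehyde
Conditions: H2 (1–3 atm), 10% Pd/C, EtOAc, rt
Reagents that add atoms: none
Why: Heterogeneous hydrogenation reduces the only C=C bond in the molecule (cis-disubstituted C1=C2) and should leave the hindered tertiary aldehyde and the silyl ether intact.

Step 9
Reactants: 14 9α-(tert-butyldimethylsilyloxy)-4β,8α,10β-trimethyl-5αH-decalin-4α-carbaldehyde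
Product: 15 9α-(tert-butyldimethylsilyloxy)-4β,8α,10β-trimethyl-4α-vinyl-5αH-decalin
Conditions: Ph3PCH3Br, KOtBu, THF, 0 to 50 °C
Reagents that add atoms: methyltriphenylphosphonium bromide, C[P+](c1ccccc1)(c1ccccc1)c1ccccc1.[Br-]
Why: Wittig methylenation works on non-enolisable neopentyl aldehydes, so the formyl group on quaternary C4 becomes a vinyl group with no risk to C4.

Step 10
Reactants: 15 9α-(tert-butyldimethylsilyloxy)-4β,8α,10β-trimethyl-4α-vinyl-5αH-decalin; 16 1-bromo-2-methylprop-1-ene
Product: 18 9α-(tert-butyldimethylsilyloxy)-4β,8α,10β-trimethyl-4α-(4-methylpent-3-en-1-yl)-5αH-decalin, via alkylborane 17 (not isolated)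
Conditions: 9-borabicyclo[3.3.1]nonane, THF, rt to 50 °C; then 16, Pd(dppf)Cl2 (5 mol%), K3PO4 (aq), DMF, 50 °C
Reagents that add atoms: none
Why: 9-BBN adds boron to the terminal carbon of the vinyl group, and B-alkyl Suzuki–Miyaura coupling of this primary borane with the vinyl bromide completes the 4-methylpent-3-enyl chain.

Step 11
Reactants: 18 9α-(tert-butyldimethylsilyloxy)-4β,8α,10β-trimethyl-4α-(4-methylpent-3-en-1-yl)-5αH-decalin
Product: 19 4β,8α,10β-trimethyl-4α-(4-methylpent-3-en-1-yl)-5αH-decalin-9α-ol
Conditions: Bu4NF, THF, 60 °C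
Reagents that add atoms: none
Why: Fluoride cleaves the Si–O bond (driven by the strong Si–F bond) and frees the axial C9 alcohol; warming compensates for the neopentyl environment.

Step 12
Reactants: 19 4β,8α,10β-trimethyl-4α-(4-methylpent-3-en-1-yl)-5αH-decalin-9α-ol
Product: 20 4β,8α,10β-trimethyl-4α-(4-methylpent-3-en-1-yl)-5αH-decalin-9-one
Conditions: Dess–Martin periodinane, CH2Cl2, rt
Reagents that add atoms: none
Why: Dess–Martin oxidation of the hindered secondary alcohol gives the C9 ketone and removes the C9 stereocentre once it has done its work.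

Step 13
Reactants: 20 4β,8α,10β-trimethyl-4α-(4-methylpent-3-en-1-yl)-5αH-decalin-9-one
Product: 22 4β,8,10β-trimethyl-4α-(4-methylpent-3-en-1-yl)-5αH-octal-8-en-9-yl trifluoromethanesulfonate, via potassium enolate 21 (not isolated)
Conditions: KN(SiMe3)2, THF, −78 °C; then PhNTf2, −78 to 0 °C; aq. NH4Cl
Reagents that add atoms: N-phenylbis(trifluoromethanesulfonimide), O=S(=O)(N(c1ccccc1)S(=O)(=O)C(F)(F)F)C(F)(F)F
Why: The ketone can enolise only towards C8 because C10 is quaternary, so O-triflation of the potassium enolate fixes the tetrasubstituted C8=C9 double bond regiospecifically and erases the C8 stereocentre.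

Step 14
Reactants: 23 4-bromobut-1-yne
Product: 25 ethyl (2E)-5-bromo-3-methylpent-2-enoate, via alkenylalane 24 (not isolated)
Conditions: AlMe3 (2 equiv), Cp2ZrCl2 (0.2 equiv), CH2Cl2, 0 °C to rt; then ClCO2Et, 0 °C to rt; aq. NaHCO3–Rochelle salt
Reagents that add atoms: trimethylaluminium, C[Al](C)C; ethyl chloroformate, CCOC(=O)Cl
Why: Zirconium-catalysed syn-carboalumination of the terminal alkyne followed by acylation of the alkenylalane with ethyl chloroformate (retention) should give the (E)-3-methyl-2-enoate with the primary bromide untouched.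

Step 15
Reactants: 22 4β,8,10β-trimethyl-4α-(4-methylpent-3-en-1-yl)-5αH-octal-8-en-9-yl trifluoromethanesulfonate; 25 ethyl (2E)-5-bromo-3-methylpent-2-enoate
Product: 27 ethyl (2E)-3-methyl-5-[4β,8,10β-trimethyl-4α-(4-methylpent-3-en-1-yl)-5αH-octal-8-en-9-yl]pent-2-enoate, via alkylzinc bromide 26 (not isolated)
Conditions: Zn dust, LiCl, THF, 50 °C; then 22, Pd(OAc)2 (5 mol%), 2-dicyclohexylphosphino-2′,6′-dimethoxybiphenyl (10 mol%), THF–NMP, 60 °C
Reagents that add atoms: none
Why: LiCl-assisted zinc insertion into the primary C–Br bond gives an ester-tolerant alkylzinc, and Negishi coupling at the enol triflate with a bulky electron-rich biarylphosphine (reductive elimination faster than β-hydride elimination) forms C9–C11 with both alkene geometries retained.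

Step 16
Reactants: 27 ethyl (2E)-3-methyl-5-[4β,8,10β-trimethyl-4α-(4-methylpent-3-en-1-yl)-5αH-octal-8-en-9-yl]pent-2-enoate
Product: 28 (2E)-3-methyl-5-[4β,8,10β-trimethyl-4α-(4-methylpent-3-en-1-yl)-5αH-octal-8-en-9-yl]pent-2-enoic acid (CNP0237483.2)
Conditions: LiOH, THF–MeOH–H2O, 40 °C; then aq. HCl to pH 3
Reagents that add atoms: lithium hydroxide, [Li+].[OH-]
Why: Saponification and acidification give the acid; no stereocentre is α to a carbonyl and the β,β-disubstituted (E)-enoate should not isomerise under these conditions.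

**Compound list**

1 | prop-2-enal (acrolein) | C=CC=O | starting material
2 | 2-(triphenylphosphoranylidene)propanal | CC(C=O)=P(c1ccccc1)(c1ccccc1)c1ccccc1 | starting material
3 | (2E)-2-methylpenta-2,4-dienal | C=C/C=C(\C)C=O | intermediate
4 | 2-[(2E)-but-2-en-1-yl]-4,4,5,5-tetramethyl-1,3,2-dioxaborolane | C/C=C/CB1OC(C)(C)C(C)(C)O1 | starting material
5 | (3R,4R,5E)-3,5-dimethylocta-1,5,7-trien-4-ol | C=C[C@@H](C)[C@@H](O)/C(C)=C/C=C | intermediate
6 | tert-butyl{[(3R,4R,5E)-3,5-dimethylocta-1,5,7-trien-4-yl]oxy}dimethylsilane | C=C[C@@H](C)[C@@H](O[Si](C)(C)C(C)(C)C)/C(C)=C/C=C | intermediate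
7 | prop-2-yn-1-ol | C#CCO | starting material
8 | (E)-alkenylalane: dimethylaluminium (2E)-3-(dimethylalumanyl)-2-methylprop-2-en-1-olate | C[Al](C)OC/C(C)=C/[Al](C)C | intermediate (not isolated)
9 | (2E)-3-iodo-2-methylprop-2-en-1-ol | OC/C(C)=C/I | intermediate
10 | 9-[(3R,4R,5E)-4-(tert-butyldimethylsilyloxy)-3,5-dimethylocta-5,7-dien-1-yl]-9-borabicyclo[3.3.1]nonane | C1CC2CCCC(C1)B2CC[C@@H](C)[C@@H](O[Si](C)(C)C(C)(C)C)/C(C)=C/C=C | intermediate (not isolated)
11 | (2E,6R,7R,8E)-7-(tert-butyldimethylsilyloxy)-2,6,8-trimethylundeca-2,8,10-trien-1-ol | OC/C(C)=C/CC[C@@H](C)[C@@H](O[Si](C)(C)C(C)(C)C)/C(C)=C/C=C | intermediate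
12 | (2E,6R,7R,8E)-7-(tert-butyldimethylsilyloxy)-2,6,8-trimethylundeca-2,8,10-trienal | O=C/C(C)=C/CC[C@@H](C)[C@@H](O[Si](C)(C)C(C)(C)C)/C(C)=C/C=C | intermediate
13 | 9α-(tert-butyldimethylsilyloxy)-4β,8α,10β-trimethyl-5αH-octal-1-ene-4α-carbaldehyde (trans-fused cycloadduct) | O=C[C@]1(C)CC=C[C@]2(C)[C@H](O[Si](C)(C)C(C)(C)C)[C@H](C)CC[C@@H]12 | intermediate
14 | 9α-(tert-butyldimethylsilyloxy)-4β,8α,10β-trimethyl-5αH-decalin-4α-carbaldehyde | O=C[C@]1(C)CCC[C@]2(C)[C@H](O[Si](C)(C)C(C)(C)C)[C@H](C)CC[C@@H]12 | intermediate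
15 | 9α-(tert-butyldimethylsilyloxy)-4β,8α,10β-trimethyl-4α-vinyl-5αH-decalin | C=C[C@]1(C)CCC[C@]2(C)[C@H](O[Si](C)(C)C(C)(C)C)[C@H](C)CC[C@@H]12 | intermediate
16 | 1-bromo-2-methylprop-1-ene | CC(C)=CBr | starting material
17 | 9-{2-[9α-(tert-butyldimethylsilyloxy)-4β,8α,10β-trimethyl-5αH-decalin-4α-yl]ethyl}-9-borabicyclo[3.3.1]nonane | C1CC2CCCC(C1)B2CC[C@]3(C)CCC[C@]4(C)[C@H](O[Si](C)(C)C(C)(C)C)[C@H](C)CC[C@@H]34 | intermediate (not isolated)
18 | 9α-(tert-butyldimethylsilyloxy)-4β,8α,10β-trimethyl-4α-(4-methylpent-3-en-1-yl)-5αH-decalin | CC(C)=CCC[C@]1(C)CCC[C@]2(C)[C@H](O[Si](C)(C)C(C)(C)C)[C@H](C)CC[C@@H]12 | intermediate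
19 | 4β,8α,10β-trimethyl-4α-(4-methylpent-3-en-1-yl)-5αH-decalin-9α-ol | CC(C)=CCC[C@]1(C)CCC[C@]2(C)[C@H](O)[C@H](C)CC[C@@H]12 | intermediate
20 | 4β,8α,10β-trimethyl-4α-(4-methylpent-3-en-1-yl)-5αH-decalin-9-one | CC(C)=CCC[C@]1(C)CCC[C@]2(C)C(=O)[C@H](C)CC[C@@H]12 | intermediate
21 | potassium 4β,8,10β-trimethyl-4α-(4-methylpent-3-en-1-yl)-5αH-octal-8-en-9-olate | CC(C)=CCC[C@]1(C)CCC[C@]2(C)C([O-])=C(C)CC[C@@H]12.[K+] | intermediate (not isolated)
22 | 4β,8,10β-trimethyl-4α-(4-methylpent-3-en-1-yl)-5αH-octal-8-en-9-yl trifluoromethanesulfonate | CC(C)=CCC[C@]1(C)CCC[C@]2(C)C(OS(=O)(=O)C(F)(F)F)=C(C)CC[C@@H]12 | intermediate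
23 | 4-bromobut-1-yne | C#CCCBr | starting material
24 | [(1E)-4-bromo-2-methylbut-1-en-1-yl]dimethylalumane | C[Al](C)/C=C(\C)CCBr | intermediate (not isolated)
25 | ethyl (2E)-5-bromo-3-methylpent-2-enoate | CCOC(=O)/C=C(\C)CCBr | intermediate
26 | [(3E)-5-ethoxy-3-methyl-5-oxopent-3-en-1-yl]zinc bromide | CCOC(=O)/C=C(\C)CC[Zn]Br | intermediate (not isolated)
27 | ethyl (2E)-3-methyl-5-[4β,8,10β-trimethyl-4α-(4-methylpent-3-en-1-yl)-5αH-octal-8-en-9-yl]pent-2-enoate | CC(C)=CCC[C@]1(C)CCC[C@]2(C)C(CC/C(C)=C/C(=O)OCC)=C(C)CC[C@@H]12 | intermediate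
28 | (2E)-3-methyl-5-[(4S,5S,10S)-4β,8,10β-trimethyl-4α-(4-methylpent-3-en-1-yl)-5αH-octal-8-en-9-yl]pent-2-enoic acid | CC(C)=CCC[C@]1(C)CCC[C@]2(C)C(CC/C(C)=C/C(=O)O)=C(C)CC[C@@H]12 | target

**Count**

Total step count: 16. Longest linear sequence: 14 steps (steps 1–3, 5–13, 15 and 16).

**Steps most likely to fail**

Step 7. The cycloaddition may stall: the diene must reach the s-cis form with the C10 methyl inside, and two quaternary centres with a 1,3-diaxial methyl pair develop. Ionisation of the allylic silyl ether by the Lewis acid, or oligomerisation of the diene, could then outrun ring closure, and endo control could erode at the higher temperature needed. The fallback sets out from trienal 12 and comes back at cycloadduct 13. Aldehyde 12 is converted with 1,2-bis(trimethylsiloxy)ethane and catalytic Me3SiOTf (CH2Cl2, −78 °C) into the ethylene acetal of the trienal F1. On warming to about −40 °C with the same acid, the acetal opens to an alkoxyallyl (oxocarbenium) cation. This is a much stronger dienophile than the aluminium-bound aldehyde and should close both rings in an ionic Diels–Alder reaction to the ethylene acetal of the cycloadduct F2. Pyridinium tosylate in wet acetone then returns 13.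

Step 15. Oxidative addition into the tetrasubstituted enol triflate flanked by a quaternary carbon may be slow, and β-hydride elimination from the alkylpalladium intermediate may compete, giving reduced triflate and chain isomers. The fallback sets out from triflate 22 and comes back at ester 27. Kumada coupling of 22 with [2-(2-methyl-1,3-dioxolan-2-yl)ethyl]magnesium bromide under Fe(acac)3 catalysis (THF–NMP, −20 °C) gives the C9 ketal-protected 3-oxobutyl compound F3. Pyridinium tosylate in wet acetone frees the C9 3-oxobutyl methyl ketone F4. Horner–Wadsworth–Emmons olefination with triethyl phosphonoacetate and NaH then gives 27, with the (E)-isomer expected to predominate and the (Z)-isomer removed by chromatography.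

Step 10. Hydroboration of the vinyl group on quaternary C4 may be sluggish and transmetalation of the hindered borane slow, so that protodeboronation takes the place of coupling. The fallback sets out from aldehyde 14 and comes back at 18. Horner–Wadsworth–Emmons olefination of 14 with triethyl phosphonoacetate and NaH (THF, reflux) gives the (E)-acrylate F5. Hydrogenation over Pd/C (no other C=C is present) gives the propanoate F6. i-Bu2AlH at −78 °C gives the propanal F7. Wittig olefination with isopropyltriphenylphosphonium iodide and n-BuLi then installs the isopropylidene terminus and gives 18.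

**Further compounds**

F1 | step 7 | ethylene acetal of trienal 12: 2-[(2E,6R,7R,8E)-7-(tert-butyldimethylsilyloxy)-6,8-dimethylundeca-2,8,10-trien-2-yl]-1,3-dioxolane | C1COC(O1)/C(C)=C/CC[C@@H](C)[C@@H](O[Si](C)(C)C(C)(C)C)/C(C)=C/C=C
F2 | step 7 | ethylene acetal of cycloadduct 13: 2-[9α-(tert-butyldimethylsilyloxy)-4β,8α,10β-trimethyl-5αH-octal-1-en-4α-yl]-1,3-dioxolane | C1COC(O1)[C@]2(C)CC=C[C@]3(C)[C@H](O[Si](C)(C)C(C)(C)C)[C@H](C)CC[C@@H]23
F3 | step 15 | 2-methyl-2-{2-[4β,8,10β-trimethyl-4α-(4-methylpent-3-en-1-yl)-5αH-octal-8-en-9-yl]ethyl}-1,3-dioxolane | CC(C)=CCC[C@]1(C)CCC[C@]2(C)C(CCC3(C)OCCO3)=C(C)CC[C@@H]12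
F4 | step 15 | 4-[4β,8,10β-trimethyl-4α-(4-methylpent-3-en-1-yl)-5αH-octal-8-en-9-yl]butan-2-one | CC(C)=CCC[C@]1(C)CCC[C@]2(C)C(CCC(C)=O)=C(C)CC[C@@H]12
F5 | step 10 | ethyl (2E)-3-[9α-(tert-butyldimethylsilyloxy)-4β,8α,10β-trimethyl-5αH-decalin-4α-yl]prop-2-enoate | CCOC(=O)/C=C/[C@]1(C)CCC[C@]2(C)[C@H](O[Si](C)(C)C(C)(C)C)[C@H](C)CC[C@@H]12
F6 | step 10 | ethyl 3-[9α-(tert-butyldimethylsilyloxy)-4β,8α,10β-trimethyl-5αH-decalin-4α-yl]propanoate | CCOC(=O)CC[C@]1(C)CCC[C@]2(C)[C@H](O[Si](C)(C)C(C)(C)C)[C@H](C)CC[C@@H]12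
F7 | step 10 | 3-[9α-(tert-butyldimethylsilyloxy)-4β,8α,10β-trimethyl-5αH-decalin-4α-yl]propanal | O=CCC[C@]1(C)CCC[C@]2(C)[C@H](O[Si](C)(C)C(C)(C)C)[C@H](C)CC[C@@H]12
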